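**Retrosynthetic overview**
- The target is the (1R,5R,7S)-bicyclo[3.3.1]nonane-2,4,9-trione with 7-exo prenyl and C5 geranyl. Both benzene rings are bought; the only ring made is the C1/C5–C9 bridge ring, closed last.
- Key disconnection C1–C8: a tertiary C8 cation (protonated isopropenyl of an (R)-lavandulyl chain) is captured by the prenyl-bearing enol carbon of a dearomatised acylphloroglucinol, as in the prenyl-cation-triggered biosynthetic closure. The same acid frees the catechol.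
- C5 quaternary carbon: two C-alkylations (lavandulyl triflate, then geranyl bromide) at one ring carbon. The other two ring carbons carry the aroyl group and a removable CO2Me group, so no prenyl/geranyl regioisomers can form.
- CO2Me is then exchanged for H and then prenyl. C7 comes from lavandulol, the C5 epimers are separated, and C1 follows from the bridge.
- Aryl ketone: Friedel–Crafts acylation of methyl 2,4,6-trihydroxybenzoate with protocatechuic acid, then a diphenylmethylene ketal.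

Assumption: (R)-(−)-lavandulol is bought as the single natural enantiomer, and dearomatised intermediates are written as one enol tautomer each.

Step 1
Reactants: 1 methyl 2,4,6-trihydroxybenzoate; 2 3,4-dihydroxybenzoic acid
Product: 3 methyl 3-(3,4-dihydroxybenzoyl)-2,4,6-trihydroxybenzoate
Conditions: BF3·OEt2, 90 °C
Reagents that add atoms: none
Why: Friedel–Crafts acylation with the BF3-activated acid at one of the two equivalent free ring positions, the new ketone then deactivating the ring against a second acylation; no stereocentre.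

Step 2
Reactants: 3 methyl 3-(3,4-dihydroxybenzoyl)-2,4,6-trihydroxybenzoate
Product: 4 methyl 3-(2,2-diphenyl-1,3-benzodioxole-5-carbonyl)-2,4,6-trihydroxybenzoate
Conditions: Ph2CCl2, Ph2O, 175 °C
Reagents that add atoms: dichlorodiphenylmethane, ClC(Cl)(c1ccccc1)c1ccccc1
Why: Ketalisation in which only the 1,2-diol can close a five-membered benzodioxole, so the three hydroxyls of the phloroglucinol ring stay free; no stereocentre.

Step 3
Reactants: 5 (R)-lavandulol
Product: 6 (R)-lavandulyl trifluoromethanesulfonate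
Conditions: Tf2O, 2,6-lutidine, CH2Cl2, −78 °C; used at once
Reagents that add atoms: trifluoromethanesulfonic anhydride, O=S(=O)(OS(=O)(=O)C(F)(F)F)C(F)(F)F
Why: O-sulfonylation of the primary alcohol, which does not touch the stereocentre, so the (R) configuration is kept.

Step 4
Reactants: 4 methyl 3-(2,2-diphenyl-1,3-benzodioxole-5-carbonyl)-2,4,6-trihydroxybenzoate; 6 (R)-lavandulyl trifluoromethanesulfonate
Product: 7 methyl 3-(2,2-diphenyl-1,3-benzodioxole-5-carbonyl)-2,4,6-trihydroxy-5-[(2S)-5-methyl-2-(prop-1-en-2-yl)hex-4-en-1-yl]benzoate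
Conditions: LiN(SiMe3)2, THF–toluene, −78 → 0 °C
Reagents that add atoms: none
Why: SN2 C-alkylation of the lithium triphenoxide at its single free ring carbon, favoured over O-alkylation by tight Li–O ion pairing and completed by re-aromatisation; the side-chain stereocentre is untouched (its descriptor changes from R to S only through CIP priorities).

Step 5
Reactants: 7 methyl 3-(2,2-diphenyl-1,3-benzodioxole-5-carbonyl)-2,4,6-trihydroxy-5-[(2S)-5-methyl-2-(prop-1-en-2-yl)hex-4-en-1-yl]benzoate; 8 geranyl bromide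
Product: 9 methyl (5R)-3-(2,2-diphenyl-1,3-benzodioxole-5-carbonyl)-5-[(2E)-3,7-dimethylocta-2,6-dien-1-yl]-2,4-dihydroxy-5-[(2S)-5-methyl-2-(prop-1-en-2-yl)hex-4-en-1-yl]-6-oxocyclohexa-1,3-diene-1-carboxylate
Conditions: NaOMe, MeOH, 0 °C → rt; preparative HPLC separation of the C5 epimers
Reagents that add atoms: none
Why: Alkylative dearomatisation (lupulone-type C-allylation in methanol) at the only alkyl-bearing ring carbon, the ester- and aroyl-bearing carbons being poor nucleophiles, which creates the future C5 quaternary centre regioselectively but without facial control (about 1:1), so the (5R) epimer is separated and carried on.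

Step 6
Reactants: 9 methyl (5R)-3-(2,2-diphenyl-1,3-benzodioxole-5-carbonyl)-5-[(2E)-3,7-dimethylocta-2,6-dien-1-yl]-2,4-dihydroxy-5-[(2S)-5-methyl-2-(prop-1-en-2-yl)hex-4-en-1-yl]-6-oxocyclohexa-1,3-diene-1-carboxylate
Product: 10 (6R)-4-(2,2-diphenyl-1,3-benzodioxole-5-carbonyl)-6-[(2E)-3,7-dimethylocta-2,6-dien-1-yl]-3,5-dihydroxy-6-[(2S)-5-methyl-2-(prop-1-en-2-yl)hex-4-en-1-yl]cyclohexa-2,4-dien-1-one
Conditions: LiCl, DMSO–H2O, 110 °C
Reagents that add atoms: none
Why: Krapcho demethoxycarbonylation, in which chloride removes the methyl group by SN2 and the resulting diketo acid loses CO2 at once, freeing the ring carbon that becomes C1; stereocentres are untouched.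

Step 7
Reactants: 10 (6R)-4-(2,2-diphenyl-1,3-benzodioxole-5-carbonyl)-6-[(2E)-3,7-dimethylocta-2,6-dien-1-yl]-3,5-dihydroxy-6-[(2S)-5-methyl-2-(prop-1-en-2-yl)hex-4-en-1-yl]cyclohexa-2,4-dien-1-one; 11 prenyl bromide
Product: 12 (6R)-4-(2,2-diphenyl-1,3-benzodioxole-5-carbonyl)-6-[(2E)-3,7-dimethylocta-2,6-dien-1-yl]-3,5-dihydroxy-2-(3-methylbut-2-en-1-yl)-6-[(2S)-5-methyl-2-(prop-1-en-2-yl)hex-4-en-1-yl]cyclohexa-2,4-dien-1-one
Conditions: NaOMe (2.2 equiv), MeOH, 0 °C
Reagents that add atoms: none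
Why: C-allylation of the cyclic β-diketone dianion at its only CH carbon, which is more nucleophilic than the aroyl-bearing triacylmethane carbon and is favoured over O-attack in protic medium; no new stereocentre.

Step 8
Reactants: 12 (6R)-4-(2,2-diphenyl-1,3-benzodioxole-5-carbonyl)-6-[(2E)-3,7-dimethylocta-2,6-dien-1-yl]-3,5-dihydroxy-2-(3-methylbut-2-en-1-yl)-6-[(2S)-5-methyl-2-(prop-1-en-2-yl)hex-4-en-1-yl]cyclohexa-2,4-dien-1-one
Product: 14 (1R,5R,7S)-3-(3,4-dihydroxybenzoyl)-5-[(2E)-3,7-dimethylocta-2,6-dien-1-yl]-4-hydroxy-8,8-dimethyl-1,7-bis(3-methylbut-2-en-1-yl)bicyclo[3.3.1]non-3-ene-2,9-dione (target), via bicyclic ketal 13 (not isolated)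
Conditions: HCO2H (neat), 35 °C; then H2O (10 vol%), 45 °C
Reagents that add atoms: none
Why: Biomimetic cationic cyclisation in which formic acid protonates the 1,1-disubstituted alkene to the tertiary C8 cation, which is captured by the prenyl-bearing enol carbon through a chair with the C7 prenyl equatorial (C7 is carried over from lavandulol and C1 is fixed by the bridge, giving 1R,5R,7S with 7-exo prenyl, while O-capture is reversible in this medium), after which the aqueous formic acid hydrolyses the diphenylmethylene ketal.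

**Compound list**
1 | methyl 2,4,6-trihydroxybenzoate | COC(=O)c1c(O)cc(O)cc1O | starting material
2 | 3,4-dihydroxybenzoic acid (protocatechuic acid) | OC(=O)c1ccc(O)c(O)c1 | starting material
3 | methyl 3-(3,4-dihydroxybenzoyl)-2,4,6-trihydroxybenzoate | COC(=O)c1c(O)cc(O)c(C(=O)c2ccc(O)c(O)c2)c1O | intermediate
4 | methyl 3-(2,2-diphenyl-1,3-benzodioxole-5-carbonyl)-2,4,6-trihydroxybenzoate | COC(=O)c1c(O)cc(O)c(C(=O)c2ccc3OC(c4ccccc4)(c4ccccc4)Oc3c2)c1O | intermediate
5 | (R)-lavandulol, (2R)-5-methyl-2-(prop-1-en-2-yl)hex-4-en-1-ol | OC[C@H](CC=C(C)C)C(C)=C | starting material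
6 | (R)-lavandulyl trifluoromethanesulfonate, (2R)-5-methyl-2-(prop-1-en-2-yl)hex-4-en-1-yl triflate | FC(F)(F)S(=O)(=O)OC[C@H](CC=C(C)C)C(C)=C | intermediate
7 | methyl 3-(2,2-diphenyl-1,3-benzodioxole-5-carbonyl)-2,4,6-trihydroxy-5-[(2S)-5-methyl-2-(prop-1-en-2-yl)hex-4-en-1-yl]benzoate | COC(=O)c1c(O)c(C[C@H](CC=C(C)C)C(C)=C)c(O)c(C(=O)c2ccc3OC(c4ccccc4)(c4ccccc4)Oc3c2)c1O | intermediate
8 | geranyl bromide, (2E)-1-bromo-3,7-dimethylocta-2,6-diene | CC(C)=CCC/C(C)=C/CBr | starting material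
9 | methyl (5R)-3-(2,2-diphenyl-1,3-benzodioxole-5-carbonyl)-5-[(2E)-3,7-dimethylocta-2,6-dien-1-yl]-2,4-dihydroxy-5-[(2S)-5-methyl-2-(prop-1-en-2-yl)hex-4-en-1-yl]-6-oxocyclohexa-1,3-diene-1-carboxylate | CC(C)=CCC/C(C)=C/C[C@@]1(C[C@H](CC=C(C)C)C(C)=C)C(O)=C(C(=O)c2ccc3OC(c4ccccc4)(c4ccccc4)Oc3c2)C(O)=C(C(=O)OC)C1=O | intermediate
10 | (6R)-4-(2,2-diphenyl-1,3-benzodioxole-5-carbonyl)-6-[(2E)-3,7-dimethylocta-2,6-dien-1-yl]-3,5-dihydroxy-6-[(2S)-5-methyl-2-(prop-1-en-2-yl)hex-4-en-1-yl]cyclohexa-2,4-dien-1-one | CC(C)=CCC/C(C)=C/C[C@@]1(C[C@H](CC=C(C)C)C(C)=C)C(O)=C(C(=O)c2ccc3OC(c4ccccc4)(c4ccccc4)Oc3c2)C(O)=CC1=O | intermediate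
11 | prenyl bromide, 1-bromo-3-methylbut-2-ene | CC(C)=CCBr | starting material
12 | (6R)-4-(2,2-diphenyl-1,3-benzodioxole-5-carbonyl)-6-[(2E)-3,7-dimethylocta-2,6-dien-1-yl]-3,5-dihydroxy-2-(3-methylbut-2-en-1-yl)-6-[(2S)-5-methyl-2-(prop-1-en-2-yl)hex-4-en-1-yl]cyclohexa-2,4-dien-1-one | CC(C)=CCC/C(C)=C/C[C@@]1(C[C@H](CC=C(C)C)C(C)=C)C(O)=C(C(=O)c2ccc3OC(c4ccccc4)(c4ccccc4)Oc3c2)C(O)=C(CC=C(C)C)C1=O | intermediate
13 | (1R,5R,7S)-3-(2,2-diphenyl-1,3-benzodioxole-5-carbonyl)-5-[(2E)-3,7-dimethylocta-2,6-dien-1-yl]-4-hydroxy-8,8-dimethyl-1,7-bis(3-methylbut-2-en-1-yl)bicyclo[3.3.1]non-3-ene-2,9-dione | CC(C)=CCC/C(C)=C/C[C@@]12C[C@H](CC=C(C)C)C(C)(C)[C@@](CC=C(C)C)(C(=O)C(C(=O)c3ccc4OC(c5ccccc5)(c5ccccc5)Oc4c3)=C1O)C2=O | intermediate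
14 | (1R,5R,7S)-3-(3,4-dihydroxybenzoyl)-5-[(2E)-3,7-dimethylocta-2,6-dien-1-yl]-4-hydroxy-8,8-dimethyl-1,7-bis(3-methylbut-2-en-1-yl)bicyclo[3.3.1]non-3-ene-2,9-dione | CC(C)=CCC/C(C)=C/C[C@@]12C[C@H](CC=C(C)C)C(C)(C)[C@@](CC=C(C)C)(C(=O)C(C(=O)c3ccc(O)c(O)c3)=C1O)C2=O | target

Total step count: 8
Longest linear sequence: 7 steps (steps 1, 2, 4, 5, 6, 7 and 8; step 3 is a one-step branch)

**Three steps most likely to fail, with fallbacks**

The first is step 4. The β-branched triflate 6 may O-alkylate the doubly acyl-deactivated triphenoxide of 4 instead of attacking its ring carbon. The fallback reverses the order of the two alkylations at this carbon and sets out from 4. Compound 4 is first C-geranylated with 8 (NaOMe, MeOH, 0 °C) to methyl 3-(2,2-diphenyl-1,3-benzodioxole-5-carbonyl)-5-[(2E)-3,7-dimethylocta-2,6-dien-1-yl]-2,4,6-trihydroxybenzoate F1. The triflate 6 is then used in the dearomatising step (LiN(SiMe3)2, toluene, −78 → 0 °C), where the fully substituted, more electron-rich carbon of F1 is the only soft site. The route is rejoined at 9, with the same epimer separation.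

The second is step 6. Chloride-mediated demethoxycarbonylation at 110 °C may be slow on the enolised ester or may degrade the gem-diallyl dienone. The fallback keeps the carboxyl carbon and turns it into the prenyl donor; it sets out from 9. Compound 9 is transesterified with 3-methylbut-2-en-1-ol through its acylketene (toluene, 100 °C, cat. 4-(dimethylamino)pyridine) to 3-methylbut-2-en-1-yl (5R)-3-(2,2-diphenyl-1,3-benzodioxole-5-carbonyl)-5-[(2E)-3,7-dimethylocta-2,6-dien-1-yl]-2,4-dihydroxy-5-[(2S)-5-methyl-2-(prop-1-en-2-yl)hex-4-en-1-yl]-6-oxocyclohexa-1,3-diene-1-carboxylate F2. Pd(PPh3)4 (5 mol%, THF, rt) then brings about decarboxylative allylation, which places the prenyl group on the carbon that loses CO2. This gives 12 directly, so compound 10 and step 7 are bypassed and the route is rejoined at 12.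

The third is step 8. Formic acid may attack the geranyl or prenyl alkenes, stop at the O-cyclised pyran, or let the cation lose H7 before ring closure, which would erase C7. The fallback generates the same C8 cation without a Brønsted acid and sets out from 12. Markovnikov hydrochlorination of only the 1,1-disubstituted alkene by hydrogen-atom transfer (Co(BF4)2·6H2O, salen-type ligand, TsCl, PhSiH3, EtOH, rt) gives the tertiary chloride (6R)-6-[(2S)-2-(2-chloropropan-2-yl)-5-methylhex-4-en-1-yl]-4-(2,2-diphenyl-1,3-benzodioxole-5-carbonyl)-6-[(2E)-3,7-dimethylocta-2,6-dien-1-yl]-3,5-dihydroxy-2-(3-methylbut-2-en-1-yl)cyclohexa-2,4-dien-1-one F3. Ionisation with silver trifluoromethanesulfonate and 2,6-di-tert-butylpyridine in (CF3)2CHOH–CH2Cl2 at −20 °C closes the ring. The route is rejoined at 13, which is now isolated, and the ketal is cleaved in a separate operation (CF3CO2H–H2O–CH2Cl2, 0 °C) to give 14.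

**Further compounds**
F1 | step 4 | methyl 3-(2,2-diphenyl-1,3-benzodioxole-5-carbonyl)-5-[(2E)-3,7-dimethylocta-2,6-dien-1-yl]-2,4,6-trihydroxybenzoate | CC(C)=CCC/C(C)=C/Cc1c(O)c(C(=O)OC)c(O)c(C(=O)c2ccc3OC(c4ccccc4)(c4ccccc4)Oc3c2)c1O
F2 | step 6 | 3-methylbut-2-en-1-yl (5R)-3-(2,2-diphenyl-1,3-benzodioxole-5-carbonyl)-5-[(2E)-3,7-dimethylocta-2,6-dien-1-yl]-2,4-dihydroxy-5-[(2S)-5-methyl-2-(prop-1-en-2-yl)hex-4-en-1-yl]-6-oxocyclohexa-1,3-diene-1-carboxylate | CC(C)=CCC/C(C)=C/C[C@@]1(C[C@H](CC=C(C)C)C(C)=C)C(O)=C(C(=O)c2ccc3OC(c4ccccc4)(c4ccccc4)Oc3c2)C(O)=C(C(=O)OCC=C(C)C)C1=O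
F3 | step 8 | (6R)-6-[(2S)-2-(2-chloropropan-2-yl)-5-methylhex-4-en-1-yl]-4-(2,2-diphenyl-1,3-benzodioxole-5-carbonyl)-6-[(2E)-3,7-dimethylocta-2,6-dien-1-yl]-3,5-dihydroxy-2-(3-methylbut-2-en-1-yl)cyclohexa-2,4-dien-1-one | CC(C)=CCC/C(C)=C/C[C@@]1(C[C@H](CC=C(C)C)C(C)(C)Cl)C(O)=C(C(=O)c2ccc3OC(c4ccccc4)(c4ccccc4)Oc3c2)C(O)=C(CC=C(C)C)C1=O
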